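**Retrosynthetic overview**
1. Last bond: C7–O acylation of the tertiary ketol core with a bis-silylated orsellinoyl chloride, silyl groups removed in the same pot; the arene is bought as orsellinic acid.
2. Pyran (ring B): 6-endo O–C3 closure of a gamma-hydroxymethylene enone onto the 3-alkynyl group; C1 comes from an amide acetal.
3. Carbocycle (ring A): the C6–C7 bond is made by an enantioselective carbene-catalysed acyl-anion addition of an enal carbon to a tethered methyl ketone; this closes the ring and sets C7 (S) in one step.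
4. Ynenal: syn Pd-catalysed addition of (E)-pent-2-en-4-ynyl acetate across 6-oxohept-2-ynal, so the full side chain is in place before the ring closure.
5. Ring order: ring A (step 4), then ring B (step 5); the aryl ring is carried in intact.

Assumption: the three starting materials are bought, and the facial sense of the carbene catalyst in step 4 is assigned by analogy; if the first run gives the (R)-ketol, the commercial mirror-image precatalyst is used and nothing else changes.

**Route**

Step 1
Reactants: 1 (E)-pent-2-en-4-yn-1-ol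
Product: 2 (E)-pent-2-en-4-yn-1-yl acetate
Conditions: Ac2O, pyridine, 4-(dimethylamino)pyridine (cat.), CH2Cl2, 0 °C → rt
Reagents that add atoms: acetic anhydride, CC(=O)OC(C)=O
Why: Routine nucleophile-catalysed O-acetylation of a primary allylic alcohol, with no stereocentre involved and the E alkene untouched.

Step 2
Reactants: 3 2-(but-3-yn-1-yl)-2-methyl-1,3-dioxolane
Product: 7 6-oxohept-2-ynal, via lithium acetylide 4 (not isolated), via hemiaminal alkoxide 5 (not isolated), via dioxolane ynal 6 (not isolated)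
Conditions: n-BuLi, THF, −78 °C; DMF, −78 → 0 °C; then 2 M aq. HCl, THF, rt
Reagents that add atoms: N,N-dimethylformamide, CN(C)C=O; water, O
Why: C-formylation of a lithium acetylide with DMF followed by an acidic quench is a standard ynal synthesis, the ketone stays masked while the strong base is present, and the same aqueous acid hydrolyses the dioxolane.

Step 3
Reactants: 7 6-oxohept-2-ynal (1.2 equiv); 2 (E)-pent-2-en-4-yn-1-yl acetate
Product: 8 [(2E,6E)-8-oxo-6-(3-oxobutyl)octa-2,6-dien-4-yn-1-yl] acetate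
Conditions: Pd(OAc)2 (3 mol %), P(2,6-(MeO)2C6H3)3 (3 mol %), THF, rt
Reagents that add atoms: none
Why: The Trost addition of a donor terminal alkyne across an acceptor alkyne (established for ynoates and ynones, of which the ynal is the more electrophilic analogue) delivers alkynyl and H syn, which places the oxobutyl chain cis to the formyl group as the ring closure needs.

Step 4
Reactants: 8 [(2E,6E)-8-oxo-6-(3-oxobutyl)octa-2,6-dien-4-yn-1-yl] acetate
Product: 9 (E)-5-[(4S)-4-hydroxy-4-methyl-3-oxocyclohex-1-en-1-yl]pent-2-en-4-yn-1-yl acetate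
Conditions: (5aS,10bR)-2-(pentafluorophenyl)-5a,10b-dihydro-4H,6H-indeno[2,1-b][1,2,4]triazolo[4,3-d][1,4]oxazin-2-ium tetrafluoroborate (10 mol %), Et3N (10 mol %), PhMe, rt
Reagents that add atoms: none
Why: Proposed new method: the triazolylidene adds to the enal carbonyl to give a Breslow intermediate whose acyl-anion carbon attacks the tethered methyl ketone through a six-membered transition state (attack from the beta carbon would need a four-membered ring), the N-C6F5 aminoindanol catalyst that favours acyl-anion over homoenolate reactivity shields one ketone face to set the (S) tertiary carbinol, and the closest known chemistry is the enantioselective intramolecular aldehyde–ketone crossed benzoin cyclisation together with enal-donor Stetter reactions of the same catalyst class.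

Step 5
Reactants: 9 (E)-5-[(4S)-4-hydroxy-4-methyl-3-oxocyclohex-1-en-1-yl]pent-2-en-4-yn-1-yl acetate
Product: 12 (E)-3-[(7S)-7-hydroxy-7-methyl-6-oxo-7,8-dihydro-6H-isochromen-3-yl]prop-2-en-1-yl acetate, via enaminone 10 (not isolated), via hydroxymethylene dienone 11 (not isolated)
Conditions: t-BuOCH(NMe2)2, PhMe, 60 °C (N2 sweep); then AcOH–H2O–THF, rt; then AgOTf (5 mol %), CH2Cl2, rt
Reagents that add atoms: tert-butoxybis(dimethylamino)methane, CC(C)(C)OC(N(C)C)N(C)C; water, O
Why: With the alpha-prime carbon quaternary the gamma CH2 is the only enolisable site, so the amide acetal condenses there to a push–pull dienaminone, hydrolysis gives the hydroxymethylene dienone, and its enol oxygen adds 6-endo to the alkyne carbon that is delta to the ketone (vinylogous aminomethylenation followed by enol–alkyne oxa-cycloisomerisation), all without touching C7.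

Step 6
Reactants: 13 orsellinic acid (2,4-dihydroxy-6-methylbenzoic acid)
Product: 14 tert-butyldimethylsilyl 2,4-bis(tert-butyldimethylsilyloxy)-6-methylbenzoate
Conditions: t-BuMe2SiCl (3.5 equiv), imidazole (7 equiv), DMF, rt
Reagents that add atoms: tert-butyldimethylsilyl chloride, CC(C)(C)[Si](C)(C)Cl
Why: Exhaustive imidazole-promoted silylation covers both phenols and the acid, and the silyl ester is the direct precursor of the acid chloride.

Step 7
Reactants: 14 tert-butyldimethylsilyl 2,4-bis(tert-butyldimethylsilyloxy)-6-methylbenzoate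
Product: 15 2,4-bis(tert-butyldimethylsilyloxy)-6-methylbenzoyl chloride
Conditions: (COCl)2, Me2NCHO (cat.), CH2Cl2, 0 °C → rt
Reagents that add atoms: oxalyl chloride, ClC(=O)C(=O)Cl
Why: Silyl esters exchange to acid chlorides under neutral Vilsmeier-type activation with oxalyl chloride, which leaves the aryl silyl ethers intact.

Step 8
Reactants: 12 (E)-3-[(7S)-7-hydroxy-7-methyl-6-oxo-7,8-dihydro-6H-isochromen-3-yl]prop-2-en-1-yl acetate; 15 2,4-bis(tert-butyldimethylsilyloxy)-6-methylbenzoyl chloride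
Product: 18 (7S)-3-[(E)-3-acetoxyprop-1-en-1-yl]-7-methyl-6-oxo-7,8-dihydro-6H-isochromen-7-yl 2,4-dihydroxy-6-methylbenzoate, via lithium alkoxide 16 (not isolated), via bis-silyl ester 17 (not isolated)
Conditions: LiN(SiMe3)2 (1.0 equiv), THF, −78 °C; 15 (1.3 equiv), −78 → 0 °C; then HF·pyridine, pyridine, 0 °C
Reagents that add atoms: none
Why: O-acylation of the preformed lithium tertiary alkoxide is the usual way to esterify a tertiary alcohol with a 2,6-disubstituted aroyl chloride and breaks no bond to C7 (configuration retained), and buffered HF·pyridine then cleaves both aryl silyl ethers without harming the allylic acetate or the pyranyl enone.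

**Compound list**
1 | (E)-pent-2-en-4-yn-1-ol | OC/C=C/C#C | starting material
2 | (E)-pent-2-en-4-yn-1-yl acetate | CC(=O)OC/C=C/C#C | intermediate
3 | 2-(but-3-yn-1-yl)-2-methyl-1,3-dioxolane | CC1(CCC#C)OCCO1 | starting material
4 | [4-(2-methyl-1,3-dioxolan-2-yl)but-1-yn-1-yl]lithium | [Li]C#CCCC1(C)OCCO1 | intermediate
5 | lithium 1-(dimethylamino)-5-(2-methyl-1,3-dioxolan-2-yl)pent-2-yn-1-olate | [Li]OC(C#CCCC1(C)OCCO1)N(C)C | intermediate
6 | 5-(2-methyl-1,3-dioxolan-2-yl)pent-2-ynal | CC1(CCC#CC=O)OCCO1 | intermediate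
7 | 6-oxohept-2-ynal | CC(=O)CCC#CC=O | intermediate
8 | [(2E,6E)-8-oxo-6-(3-oxobutyl)octa-2,6-dien-4-yn-1-yl] acetate (formyl cis to the oxobutyl chain) | CC(=O)CC/C(C#C/C=C/COC(C)=O)=C\C=O | intermediate
9 | (E)-5-[(4S)-4-hydroxy-4-methyl-3-oxocyclohex-1-en-1-yl]pent-2-en-4-yn-1-yl acetate | CC(=O)OC/C=C/C#CC1=CC(=O)[C@@](C)(O)CC1 | intermediate
10 | (E)-5-[(4S,6E)-6-[(dimethylamino)methylidene]-4-hydroxy-4-methyl-3-oxocyclohex-1-en-1-yl]pent-2-en-4-yn-1-yl acetate | CC(=O)OC/C=C/C#CC1=CC(=O)[C@@](C)(O)C/C1=C\N(C)C | intermediate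
11 | (E)-5-[(4S,6Z)-4-hydroxy-6-(hydroxymethylidene)-4-methyl-3-oxocyclohex-1-en-1-yl]pent-2-en-4-yn-1-yl acetate | CC(=O)OC/C=C/C#CC1=CC(=O)[C@@](C)(O)C/C1=C/O | intermediate
12 | (E)-3-[(7S)-7-hydroxy-7-methyl-6-oxo-7,8-dihydro-6H-isochromen-3-yl]prop-2-en-1-yl acetate | CC(=O)OC/C=C/C1=CC2=CC(=O)[C@@](C)(O)CC2=CO1 | intermediate
13 | orsellinic acid (2,4-dihydroxy-6-methylbenzoic acid) | Cc1cc(O)cc(O)c1C(=O)O | starting material
14 | tert-butyldimethylsilyl 2,4-bis(tert-butyldimethylsilyloxy)-6-methylbenzoate | Cc1cc(O[Si](C)(C)C(C)(C)C)cc(O[Si](C)(C)C(C)(C)C)c1C(=O)O[Si](C)(C)C(C)(C)C | intermediate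
15 | 2,4-bis(tert-butyldimethylsilyloxy)-6-methylbenzoyl chloride | Cc1cc(O[Si](C)(C)C(C)(C)C)cc(O[Si](C)(C)C(C)(C)C)c1C(=O)Cl | intermediate
16 | lithium (7S)-alkoxide of 12 | CC(=O)OC/C=C/C1=CC2=CC(=O)[C@@](C)(O[Li])CC2=CO1 | intermediate
17 | (7S)-3-[(E)-3-acetoxyprop-1-en-1-yl]-7-methyl-6-oxo-7,8-dihydro-6H-isochromen-7-yl 2,4-bis(tert-butyldimethylsilyloxy)-6-methylbenzoate | CC(=O)OC/C=C/C1=CC2=CC(=O)[C@@](C)(OC(=O)c3c(C)cc(O[Si](C)(C)C(C)(C)C)cc3O[Si](C)(C)C(C)(C)C)CC2=CO1 | intermediate
18 | (7S)-3-[(E)-3-acetoxyprop-1-en-1-yl]-7-methyl-6-oxo-7,8-dihydro-6H-isochromen-7-yl 2,4-dihydroxy-6-methylbenzoate | CC(=O)OC/C=C/C1=CC2=CC(=O)[C@@](C)(OC(=O)c3c(C)cc(O)cc3O)CC2=CO1 | target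

**Step count**
Total: 8 steps. Longest linear sequence: 5 steps (3 → 7 → 8 → 9 → 12 → 18; steps 2, 3, 4, 5, 8).

**Steps most likely to fail, with fallbacks**

Step 4 is the riskiest. An enal-derived Breslow intermediate can divert into homoenolate or acyl-azolium chemistry, and in 8 it is conjugated through the enyne to an allylic acetate that could leave. The fallback sets out from 7 and comes back at 9, and attaches the side chain only after ring A is closed. Addition of ethynyltriisopropylsilane to 7 under the step 3 catalyst gives (E)-6-oxo-3-[(triisopropylsilyl)ethynyl]hept-2-enal F1, a donor with no leaving group and a shorter conjugated path. The same triazolium-catalysed cyclisation gives (S)-6-hydroxy-6-methyl-3-[(triisopropylsilyl)ethynyl]cyclohex-2-en-1-one F2. Bu4NF buffered with AcOH frees (S)-3-ethynyl-6-hydroxy-6-methylcyclohex-2-en-1-one F3. Sonogashira coupling (PdCl2(PPh3)2, CuI, Et3N) with (E)-3-iodoprop-2-en-1-yl acetate F4, made by acetylating commercial (E)-3-iodoprop-2-en-1-ol, then gives 9.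

Step 5 is next. The hot amide acetal and the dimethylamine it releases may add to the electron-poor enyne or cleave the acetate faster than the gamma CH2 condenses. The fallback sets out from 9 and comes back at 11, and brings in C1 with an electrophile instead. Me3SiOTf and Et3N give the bis(trimethylsilyl) dienol ether (E)-5-[(4S)-4-methyl-4,5-bis(trimethylsilyloxy)cyclohexa-1,5-dien-1-yl]pent-2-en-4-yn-1-yl acetate F5. A vinylogous Mukaiyama reaction with HC(OMe)3 and BF3·OEt2 at −78 °C puts the masked formyl group on the gamma carbon and gives (E)-5-[(4S)-6-(dimethoxymethyl)-4-methyl-3-oxo-4-(trimethylsilyloxy)cyclohex-1-en-1-yl]pent-2-en-4-yn-1-yl acetate F6, as both C6 epimers, which does not matter. Aqueous AcOH removes the acetal and the silyl ether to give 11, which is closed with AgOTf as in step 5.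

Step 8 is third. A tertiary alkoxide next to a ketone must attack an aroyl chloride flanked by a methyl and a silyloxy group, and the core must survive the base. The fallback sets out from 12 and comes back at 18, and builds the arene on the ester oxygen instead of acylating with it. Commercial 2,2,6-trimethyl-4H-1,3-dioxin-4-one is C-acetylated (LiN(SiMe3)2, AcCl) to 2,2-dimethyl-6-(2-oxopropyl)-4H-1,3-dioxin-4-one F7. A second acetylation through its dianion (LiN(i-Pr)2, N-acetylimidazole) gives 6-(2,4-dioxopentyl)-2,2-dimethyl-4H-1,3-dioxin-4-one F8. Heating F8 with 12 in PhMe at 110 °C expels acetone and gives the unhindered acylketene 3,5,7-trioxooct-1-en-1-one F9. The tertiary alcohol traps it as (7S)-3-[(E)-3-acetoxyprop-1-en-1-yl]-7-methyl-6-oxo-7,8-dihydro-6H-isochromen-7-yl 3,5,7-trioxooctanoate F10. K2CO3 in i-PrOH–CH2Cl2 followed by CF3CO2H brings about aldol ring closure and dehydration to the free orsellinate 18, with no protecting groups.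

**Further compounds**
F1 | step 4 | (E)-6-oxo-3-[(triisopropylsilyl)ethynyl]hept-2-enal | CC(=O)CC/C(C#C[Si](C(C)C)(C(C)C)C(C)C)=C\C=O
F2 | step 4 | (S)-6-hydroxy-6-methyl-3-[(triisopropylsilyl)ethynyl]cyclohex-2-en-1-one | CC(C)[Si](C#CC1=CC(=O)[C@@](C)(O)CC1)(C(C)C)C(C)C
F3 | step 4 | (S)-3-ethynyl-6-hydroxy-6-methylcyclohex-2-en-1-one | C#CC1=CC(=O)[C@@](C)(O)CC1
F4 | step 4 | (E)-3-iodoprop-2-en-1-yl acetate | CC(=O)OC/C=C/I
F5 | step 5 | (E)-5-[(4S)-4-methyl-4,5-bis(trimethylsilyloxy)cyclohexa-1,5-dien-1-yl]pent-2-en-4-yn-1-yl acetate | CC(=O)OC/C=C/C#CC1=CC[C@](C)(O[Si](C)(C)C)C(O[Si](C)(C)C)=C1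
F6 | step 5 | (E)-5-[(4S)-6-(dimethoxymethyl)-4-methyl-3-oxo-4-(trimethylsilyloxy)cyclohex-1-en-1-yl]pent-2-en-4-yn-1-yl acetate (C6 epimers) | CC(=O)OC/C=C/C#CC1=CC(=O)[C@@](C)(O[Si](C)(C)C)CC1C(OC)OC
F7 | step 8 | 2,2-dimethyl-6-(2-oxopropyl)-4H-1,3-dioxin-4-one | CC(=O)CC1=CC(=O)OC(C)(C)O1
F8 | step 8 | 6-(2,4-dioxopentyl)-2,2-dimethyl-4H-1,3-dioxin-4-one | CC(=O)CC(=O)CC1=CC(=O)OC(C)(C)O1
F9 | step 8 | 3,5,7-trioxooct-1-en-1-one (acylketene) | CC(=O)CC(=O)CC(=O)C=C=O
F10 | step 8 | (7S)-3-[(E)-3-acetoxyprop-1-en-1-yl]-7-methyl-6-oxo-7,8-dihydro-6H-isochromen-7-yl 3,5,7-trioxooctanoate | CC(=O)OC/C=C/C1=CC2=CC(=O)[C@@](C)(OC(=O)CC(=O)CC(=O)CC(C)=O)CC2=CO1
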